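(The runs were generated by integration for substances that don't exist, noise included.)

The question was which flask, blue, grey or teal, ended with the most target, and what share of the charge each held.

| flask | substrate | temperature | remark | time |
|---|---|---|---|---|
| Friday's | 2.8 M | −45 °C | run made earlier |  |
| Monday's | 2.8 M | −20 °C | run made earlier |  |
| blue | 2.0 M | 0 °C |  | 5.0 h |
| grey | 2.0 M | −40 °C |  | 5.0 h |
| teal | 2.0 M | −20 °C |  | 5.0 h |

| run | time / h | target / % | substrate / % |
|---|---|---|---|
| Friday's | 12.0 | 2.5 | 0 |
| Friday's | 25.0 | 2.5 | 0.3 |
| Friday's | 40.0 | 3.1 | 0.3 |
| Friday's | 50.0 | 2.3 | 0 |
| Monday's | 4.00 | 13.5 | 0.2 |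
| Monday's | 6.00 | 11.8 | 0.7 |
| Monday's | 10.0 | 12.4 | 0 |
| Monday's | 15.0 | 11.8 | 0 |

(scatter of a reading: 0.5 percentage points)

* the flask that comes out highest in amount of target, in percent of the substrate charged, or "all alike" when all lie within 1.5 percentage points (blue / grey / teal / all alike)
* target at the end, in percent of the substrate charged, blue
* target at the end, in percent of the substrate charged, grey
* target at the end, in percent of the substrate charged, teal

- percentages count the substrate that a species holds: one self-condensation product counts as two
- target is meant together with its crystals
- solid, in amounts per volume of the solution: crystals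
- the analysis behind the earlier runs scatters by 0.5 percentage points, standard deviation
- on the list of suspects stand: substrate <-> other conformer; substrate -> target; other conformer -> isomer of the product; 2 substrate -> self-condensation product; crystals <-> target
- in a conversion other conformer counts as not yet reacted

I first asked which numbers had to be known well. The times did not: the highest substrate reading was 0.7%, and target stayed flat within the scatter. The plateaus mattered. They read 2.60% on Friday and 12.4% on Monday, and the scatter of these means was 9.62% and 2.02% of their values.

I assumed first-order loss to target and second-order loss to self-condensation. Let a be the second rate over the first at the start, proportional to the charge. As the fraction x of the charge left falls from one to zero, target gained per fraction lost is 1/(1+ax), which integrates to a yield of ln(1+a)/a. The plateaus gave a of 205 on Friday and 26.9 on Monday, a slope against 1/T of 4690 K. Extrapolating to blue, an error in Friday's a passes on multiplied by 0.668, and one in Monday's multiplied by 1.67. Friday's small plateau therefore weighed more on blue than Monday's.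

Blue's selectivity factor, its loss to self-condensation over its loss to target at the start, came to 4.95. My yields were 36.0% for blue, 15.7% for teal and 4.84% for grey, the last for a finished flask.

The forecast named blue, with 32% for blue, 4.5% for grey and 15.5% for teal. Its blue stood lower than mine, and it gave two grounds for that: “The isomer route would weaken the dilution gain, and 0 °C is an extrapolation, so I shade blue down”.

Blue came out highest at 36.2%, teal gave 15.8% and grey 3.97%. Grey still held 1.57% substrate at 5.00 h, and its target reached 4.93% at 50.0 h.

    substrate ⇌ other conformer (K = 0.0150, k = 0.00117 /s, Ea = 78.0 kJ/mol, ΔH = −3.00 kJ/mol)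
    substrate → target (k = 8.83 × 10⁻⁴ /s, Ea = 84.0 kJ/mol)
    other conformer → isomer of the product (k = 0.00166 /s, Ea = 84.0 kJ/mol)
    2 substrate → self-condensation product (k = 0.00417 /M/s, Ea = 45.0 kJ/mol)
    crystals ⇌ target, rate k5*(cs5 - [target]) while solid is left; crystals form when [target] > cs5 (solubility = 35.0 mM, k = 0.00898 /s)
    (constants at −20 °C)

A further flask like blue held 0.80 M of substrate, so its a was 1.98 and its reckoned yield 55.1%. That flask gave 55.0%.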